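The target of this flask is asked for as a share of target plus side product, so I asked first what the end state must hold.

| setting | north-east | flask |
|---|---|---|
| starting material | 15 mM | 10 mM |
| remark | run made earlier |  |
| time |  | 1.0 h |

- north-east (time / min: target / %, side product / %, starting material / %): 0.667: 10.4, 1.7, 77.6; 2.00: 26.5, 3.4, 45.9; 3.00: 31.3, 3.2, 34.0; 5.00: 38.8, 5.3, 19.4; 8.00: 40.2, 7.6, 9.2; 10.0: 41.1, 7.3, 5.9; 12.0: 37.9, 8.8, 3.1

(standard deviation of a reading: 1 percentage point)

- share of target in target plus side product at 3.0 s
- share of target in target plus side product at 1.0 h

- a reading or a percentage of target counts all its forms, free or not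
- a reading of starting material is of its free form alone

On the first rung of the ladder stood the starting material. In the north-east run, from 2.00 min to 10.0 min, it fell with a rate constant of 0.256 min⁻¹, a half-life of 2.70 min, far shorter than the 1.0 h of the flask. So I expected full conversion in the flask well before its end, and I assumed that side product, once made, stays.

The last reading gave 9.08 % of the consumed material as side product. I called this the side-product ceiling, the percentage of the charge that side product reaches at full conversion, the selectivity of that branch, and carried it over to the flask.

On the second rung stood target. Between the last two readings it fell at 0.0405 min⁻¹, a half-life of 17.1 min, longer than that of the starting material but shorter than the run. Two scattered readings, with starting material still read at 3.1 %, make that figure loose. Continued to 1.0 h, that rate gave me an estimate of 5.42 % target, so my estimate of [target]/([target]+[side product]) came to 37.4 %. The earliest reading lies later than 3.0 s, so I offered no early share.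

The forecast gave 89 % at 3.0 s and 40 % at 1.0 h, with “target about 12, side product about 18”; my target and side product differed, at 5.42 % and 9.08 %.

The flask gave 99.6 % at 3.0 s and 25.2 % at 1.0 h.

    starting material → target (k = 0.190 min⁻¹)
    starting material → intermediate A (k = 0.0290 min⁻¹)
    starting material → intermediate B (k = 0.0990 min⁻¹)
    intermediate B ⇌ intermediate C (K = 2.00, k = 0.0140 min⁻¹)
    intermediate A → side product (k = 1.10 min⁻¹)
    intermediate B ⇌ intermediate D (K = 0.790, k = 1.50 min⁻¹)
    target → over-reaction product (k = 0.0540 min⁻¹)
    starting material + target ⇌ idle adduct, settled at all times (K = 79.0 M⁻¹)

At 1.00 h the flask held 9.12 % side product and 3.08 % target, against my 5.42 %; that target with the ceiling gives 25.3 %. The neighbour flask was charged with 17 mM of starting material, and 0 % of it remained at the same time. Its 3.24 % target with the ceiling gives 26.3 %. That neighbour flask held 9.12 % side product, and its share came to 26.2 %.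

(The runs are calculated for an exercise, and the scatter is random.)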